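Numbering is that of the 2,3-dihydrobenzofuran (O1, C2, C3, C3a–C7a); ring A is the benzo ring, ring B the dihydrofuran, ring C the aryl group on C2.
Retrosynthetic cuts, in order: C5–propenyl (Suzuki–Miyaura), the methyl of the ring-C 4-methoxyl, O1–C2 (opening ring B), the two hydrogens across C2–C3, and finally C2=C3 (Horner–Wadsworth–Emmons), leaving a ring-A phosphonate and a ring-C aldehyde.
Enabling feature: ring C bears an oxygen para to C2. As a free 4-hydroxy-3,5-dimethoxyphenyl group it can be oxidised to a para-quinone methide whose exocyclic carbon is C2, and attack of the ring-A oxygen O1 on C2 closes a five-membered ring.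
Forward order: rings A and C are bought and joined through C2=C3, the alkene is hydrogenated, both phenols are freed, ring B is closed, the 4-hydroxyl is methylated, and the propenyl group is coupled on at C5.
Stereochemistry: C3 comes from an iridium-catalysed asymmetric hydrogenation of the E-alkene, C2 from C3 during ring closure (trans, favoured kinetically and thermodynamically), and the E-propenyl geometry from the boronic acid.
The C5 bromine serves twice: as the coupling handle and as a para-blocking, deactivating group that keeps the ring-A phenol out of the oxidation.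

Key step: step 9

Assumption: the sense of induction known for (E)-1,2-diphenylpropene, where (S)-tBu-PHOX gives the (R)-alkane, is taken to hold for the stilbene of step 6, so the (R)-ligand is specified for the (S)-product (tBu-PHOX = 4-tert-butyl-2-[2-(diphenylphosphanyl)phenyl]-4,5-dihydrooxazole; BArF = tetrakis[3,5-bis(trifluoromethyl)phenyl]borate).

Step 1
Reactants: 1 5-bromo-2-hydroxy-3-methoxybenzaldehyde
Product: 2 5-bromo-2-isopropoxy-3-methoxybenzaldehyde
Conditions: 2-bromopropane, K2CO3, DMF, 70 °C
Reagents that add atoms: 2-bromopropane, CC(C)Br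
Why: Williamson etherification of an acidic phenol, giving an isopropyl ether that withstands the Grignard reagent, PBr3, hot phosphite, strong base and hydrogenation, and that BCl3 can later remove without touching aryl methyl ethers or the aryl bromide.

Step 2
Reactants: 2 5-bromo-2-isopropoxy-3-methoxybenzaldehyde
Product: 3 (±)-1-(5-bromo-2-isopropoxy-3-methoxyphenyl)ethanol
Conditions: MeMgBr, THF, −20 → 0 °C
Reagents that add atoms: methylmagnesium bromide, C[Mg]Br
Why: Grignard 1,2-addition to the aldehyde is much faster than any bromine–magnesium exchange with MeMgBr, and the racemic carbinol centre is of no consequence because it becomes sp2 in step 6.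

Step 3
Reactants: 3 (±)-1-(5-bromo-2-isopropoxy-3-methoxyphenyl)ethanol
Product: 4 (±)-5-bromo-1-(1-bromoethyl)-2-isopropoxy-3-methoxybenzene
Conditions: PBr3, CH2Cl2, 0 °C
Reagents that add atoms: phosphorus tribromide, BrP(Br)Br
Why: Bromodehydroxylation of a secondary benzylic alcohol with PBr3, run cold and taken on crude to limit loss of HBr to the styrene, under conditions the isopropyl and methyl ethers tolerate.

Step 4
Reactants: 4 (±)-5-bromo-1-(1-bromoethyl)-2-isopropoxy-3-methoxybenzene
Product: 5 (±)-diethyl [1-(5-bromo-2-isopropoxy-3-methoxyphenyl)ethyl]phosphonate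
Conditions: P(OEt)3 (neat, excess), 130 °C
Reagents that add atoms: triethyl phosphite, CCOP(OCC)OCC
Why: Michaelis–Arbuzov reaction, known for 1-arylethyl bromides, in which the phosphite displaces the activated benzylic bromide and gives up one ethyl group to bromide, the volatile bromoethane distilling out while the aryl bromide stays inert.

Step 5
Reactants: 6 4-hydroxy-3,5-dimethoxybenzaldehyde
Product: 7 4-isopropoxy-3,5-dimethoxybenzaldehyde
Conditions: 2-bromopropane, K2CO3, DMF, 80 °C
Reagents that add atoms: 2-bromopropane, CC(C)Br
Why: Williamson etherification that masks the phenol, whose phenoxide would otherwise deactivate the aldehyde in step 6, with the same group as on ring A so that one reagent frees both phenols later.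

Step 6
Reactants: 5 (±)-diethyl [1-(5-bromo-2-isopropoxy-3-methoxyphenyl)ethyl]phosphonate; 7 4-isopropoxy-3,5-dimethoxybenzaldehyde
Product: 8 5-bromo-2-isopropoxy-1-[(E)-1-(4-isopropoxy-3,5-dimethoxyphenyl)prop-1-en-2-yl]-3-methoxybenzene
Conditions: KOtBu, THF, 0 °C → rt
Reagents that add atoms: none
Why: Horner–Wadsworth–Emmons olefination of a non-enolisable aromatic aldehyde with a benzylic phosphonate carbanion, in which reversible addition lets elimination run through the less crowded arrangement with the two aryl groups anti, so the E-alkene should dominate, and the Z-isomer, which would give the wrong enantiomer in step 7, is removed by chromatography and crystallisation.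

Step 7
Reactants: 8 5-bromo-2-isopropoxy-1-[(E)-1-(4-isopropoxy-3,5-dimethoxyphenyl)prop-1-en-2-yl]-3-methoxybenzene
Product: 9 5-bromo-2-isopropoxy-1-[(2S)-1-(4-isopropoxy-3,5-dimethoxyphenyl)propan-2-yl]-3-methoxybenzene
Conditions: [Ir(cod)((R)-tBu-PHOX)]BArF (2 mol %), H2 (50 bar), CH2Cl2, rt
Reagents that add atoms: none
Why: Iridium-catalysed asymmetric hydrogenation of an unfunctionalised E-trisubstituted aryl alkene, for which (E)-α-methylstilbene is the benchmark of cationic P,N-ligated iridium catalysts, where the ligand pocket takes the alkene with its single vinylic hydrogen in the crowded quadrant so that H2 reaches one face only and sets C3 as S, while the aryl bromide and the ethers are inert to this catalyst.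

Step 8
Reactants: 9 5-bromo-2-isopropoxy-1-[(2S)-1-(4-isopropoxy-3,5-dimethoxyphenyl)propan-2-yl]-3-methoxybenzene
Product: 10 4-bromo-2-[(2S)-1-(4-hydroxy-3,5-dimethoxyphenyl)propan-2-yl]-6-methoxyphenol
Conditions: BCl3 (4 equiv), CH2Cl2, −78 → 0 °C
Reagents that add atoms: none
Why: Lewis-acid ether cleavage in which BCl3 binds the ether oxygen and chloride removes the secondary isopropyl group far faster than a methyl group, a selectivity long used for isopropyl-protected phenols next to methoxy groups, with neither the aryl bromide nor C3 affected.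

Step 9
Reactants: 10 4-bromo-2-[(2S)-1-(4-hydroxy-3,5-dimethoxyphenyl)propan-2-yl]-6-methoxyphenol
Product: 12 4-[(2R,3R)-5-bromo-7-methoxy-3-methyl-2,3-dihydro-1-benzofuran-2-yl]-2,6-dimethoxyphenol, via para-quinone methide 11 (not isolated)
Conditions: Ag2O (1.2 equiv), CH2Cl2, rt, dark
Reagents that add atoms: none
Why: Ag2O takes two electrons and two protons from the 4-alkyl-2,6-dimethoxyphenol of ring C, the established entry to para-quinone methides of this phenol class, and gives 11 with C2 as its exocyclic electrophilic terminus. The ring-A hydroxyl then adds to C2 in a 1,6-oxa-conjugate addition (5-exo-trig, the breaking C2=C1' bond lying outside the new ring), which rearomatises ring C and closes ring B; this is the same closing event as in silver oxide couplings of propenylphenols to dihydrobenzofuran neolignans. C2 is controlled by C3: allylic 1,3-strain holds the C3–H bond in the plane of the quinone methide, ring A and the methyl group then lie on opposite faces, and attack of O1 from its own face places the C2 aryl group anti to the C3 methyl, giving (2R,3R), the C3 descriptor changing from S to R only because C2 now carries oxygen. Because 12 is a 4-hydroxybenzyl aryl ether it can revert to 11, so any cis isomer should drain to the more stable trans one. The step needs oxidation at ring C only: two ortho methoxy groups and a para alkyl group make that phenol the easier one to oxidise, while the ring-A phenol is deactivated and para-blocked by bromine and carries no propenyl group yet. Ring closure must also outrun tautomerisation of 11 to the stilbene (which would erase C3) and a second oxidation of 12, which the intramolecular five-membered capture, the neutral aprotic medium and the near-stoichiometric charge of oxidant should secure.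

Step 10
Reactants: 12 4-[(2R,3R)-5-bromo-7-methoxy-3-methyl-2,3-dihydro-1-benzofuran-2-yl]-2,6-dimethoxyphenol
Product: 13 (2R,3R)-5-bromo-7-methoxy-3-methyl-2-(3,4,5-trimethoxyphenyl)-2,3-dihydro-1-benzofuran
Conditions: MeI, K2CO3, acetone, rt
Reagents that add atoms: iodomethane, CI
Why: Williamson O-methylation as routinely applied to phenolic dihydrobenzofuran neolignans, which also removes the free para-hydroxyl and so locks the O1–C2 bond against re-opening, fixing C2 and C3 from here on.

Step 11
Reactants: 13 (2R,3R)-5-bromo-7-methoxy-3-methyl-2-(3,4,5-trimethoxyphenyl)-2,3-dihydro-1-benzofuran; 14 (E)-prop-1-enylboronic acid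
Product: 15 (2R,3R)-7-methoxy-3-methyl-5-[(E)-prop-1-enyl]-2-(3,4,5-trimethoxyphenyl)-2,3-dihydro-1-benzofuran
Conditions: PdCl2(dppf) (5 mol %), K2CO3, 1,4-dioxane/H2O, 85 °C
Reagents that add atoms: none
Why: Suzuki–Miyaura coupling of an aryl bromide with an alkenylboronic acid, which retains alkene geometry through transmetalation and reductive elimination so that the E-propenyl group of 14 is carried into the target, the carbonate base leaving both sp3 centres untouched.

Compound list
1 | 5-bromo-2-hydroxy-3-methoxybenzaldehyde | O=Cc1cc(Br)cc(OC)c1O | starting material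
2 | 5-bromo-2-isopropoxy-3-methoxybenzaldehyde | O=Cc1cc(Br)cc(OC)c1OC(C)C | intermediate
3 | (±)-1-(5-bromo-2-isopropoxy-3-methoxyphenyl)ethanol | CC(O)c1cc(Br)cc(OC)c1OC(C)C | intermediate
4 | (±)-5-bromo-1-(1-bromoethyl)-2-isopropoxy-3-methoxybenzene | CC(Br)c1cc(Br)cc(OC)c1OC(C)C | intermediate
5 | (±)-diethyl [1-(5-bromo-2-isopropoxy-3-methoxyphenyl)ethyl]phosphonate | CCOP(=O)(OCC)C(C)c1cc(Br)cc(OC)c1OC(C)C | intermediate
6 | 4-hydroxy-3,5-dimethoxybenzaldehyde (syringaldehyde) | COc1cc(C=O)cc(OC)c1O | starting material
7 | 4-isopropoxy-3,5-dimethoxybenzaldehyde | COc1cc(C=O)cc(OC)c1OC(C)C | intermediate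
8 | 5-bromo-2-isopropoxy-1-[(E)-1-(4-isopropoxy-3,5-dimethoxyphenyl)prop-1-en-2-yl]-3-methoxybenzene | COc1cc(Br)cc(/C(C)=C/c2cc(OC)c(OC(C)C)c(OC)c2)c1OC(C)C | intermediate
9 | 5-bromo-2-isopropoxy-1-[(2S)-1-(4-isopropoxy-3,5-dimethoxyphenyl)propan-2-yl]-3-methoxybenzene | COc1cc(Br)cc([C@@H](C)Cc2cc(OC)c(OC(C)C)c(OC)c2)c1OC(C)C | intermediate
10 | 4-bromo-2-[(2S)-1-(4-hydroxy-3,5-dimethoxyphenyl)propan-2-yl]-6-methoxyphenol | COc1cc(Br)cc([C@@H](C)Cc2cc(OC)c(O)c(OC)c2)c1O | intermediate
11 | 4-[(2S)-2-(5-bromo-2-hydroxy-3-methoxyphenyl)propylidene]-2,6-dimethoxycyclohexa-2,5-dien-1-one | COc1cc(Br)cc([C@@H](C)C=C2C=C(OC)C(=O)C(OC)=C2)c1O | intermediate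
12 | 4-[(2R,3R)-5-bromo-7-methoxy-3-methyl-2,3-dihydro-1-benzofuran-2-yl]-2,6-dimethoxyphenol | Brc1cc(OC)c2c(c1)[C@@H](C)[C@H](c1cc(OC)c(O)c(OC)c1)O2 | intermediate
13 | (2R,3R)-5-bromo-7-methoxy-3-methyl-2-(3,4,5-trimethoxyphenyl)-2,3-dihydro-1-benzofuran | Brc1cc(OC)c2c(c1)[C@@H](C)[C@H](c1cc(OC)c(OC)c(OC)c1)O2 | intermediate
14 | (E)-prop-1-enylboronic acid | C/C=C/B(O)O | starting material
15 | (2R,3R)-7-methoxy-3-methyl-5-[(E)-prop-1-enyl]-2-(3,4,5-trimethoxyphenyl)-2,3-dihydro-1-benzofuran | C/C=C/c1cc(OC)c2c(c1)[C@@H](C)[C@H](c1cc(OC)c(OC)c(OC)c1)O2 | target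

Total step count: 11. Longest linear sequence: 10 steps (steps 1–4 and 6–11, from 1).

Steps most likely to fail

Step 9.
- **What may go wrong:** competing oxidation of the ring-A phenol, a second oxidation of the product phenol, a prototropic shift in the quinone methide that erases the C3 centre, or intermolecular addition leading to oligomers.
- **Fallback (sets out from 8, returns at 12):** the same electrophile at C2 is reached by dehydration instead of oxidation.
  - Asymmetric hydroboration of 8 with monoisopinocampheylborane (antipode assigned by correlation with 9), followed by NaOH/H2O2, adds hydrogen to C3 and hydroxyl to C2 on one face. This should give (1R,2R)-2-(5-bromo-2-isopropoxy-3-methoxyphenyl)-1-(4-isopropoxy-3,5-dimethoxyphenyl)propan-1-ol F1.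
  - BCl3 in CH2Cl2 (−78 → 0 °C) should strip both isopropyl groups and ionise the para-oxygenated benzylic carbinol in the same flask.
  - Loss of water then gives 11 with no oxidant present, and 11 closes to 12.
  - Acid-induced closure of 1-aryl-2-(2-hydroxyaryl)propan-1-ols to trans-2-aryl-3-methyl-2,3-dihydrobenzofurans is a standard ring closure in this family.

Step 7.
- **What may go wrong:** slow turnover, because the ortho-isopropoxy group twists ring A out of conjugation and crowds the alkene; acid-promoted E/Z isomerisation by iridium hydrides; or poor facial selectivity.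
- **Fallback (sets out from 8, returns at 9):** asymmetric induction is given up in favour of resolution.
  - The more reactive achiral catalyst [Ir(cod)(PCy3)(py)]PF6 (H2, CH2Cl2, rt), which also spares aryl bromides, should give racemic 5-bromo-2-isopropoxy-1-[1-(4-isopropoxy-3,5-dimethoxyphenyl)propan-2-yl]-3-methoxybenzene F2.
  - Preparative supercritical-fluid chromatography on an amylose tris(3,5-dimethylphenylcarbamate) phase separates the enantiomers, and the (S)-enantiomer is 9.

Step 6.
- **What may go wrong:** incomplete E-selectivity, sluggish addition of the hindered tertiary carbanion, or difficult removal of the geometric isomer.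
- **Fallback (sets out from 2, returns at 8):** the alkene geometry is fixed by syn-carbometalation.
  - Ohira–Bestmann homologation of 2 (dimethyl (1-diazo-2-oxopropyl)phosphonate, K2CO3, MeOH) gives 5-bromo-1-ethynyl-2-isopropoxy-3-methoxybenzene F3.
  - Negishi methylalumination (Me3Al, Cp2ZrCl2 cat., CH2Cl2) and iodinolysis (I2, THF) give 5-bromo-1-[(E)-1-iodoprop-1-en-2-yl]-2-isopropoxy-3-methoxybenzene F4.
  - For ring C, commercial 4-bromo-2,6-dimethoxyphenol is O-isopropylated as in step 5 to 5-bromo-2-isopropoxy-1,3-dimethoxybenzene F5.
  - Bromine–lithium exchange and borylation (n-BuLi, B(OiPr)3, then aqueous acid) give (4-isopropoxy-3,5-dimethoxyphenyl)boronic acid F6.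
  - Suzuki–Miyaura coupling of F4 with F6 (Pd(PPh3)4, K2CO3, THF/H2O, 40 °C) should engage the alkenyl iodide well before the aryl bromide and, with retention of geometry, give 8.

Further compounds
F1 | step 9 | (1R,2R)-2-(5-bromo-2-isopropoxy-3-methoxyphenyl)-1-(4-isopropoxy-3,5-dimethoxyphenyl)propan-1-ol | COc1cc(Br)cc([C@@H](C)[C@@H](O)c2cc(OC)c(OC(C)C)c(OC)c2)c1OC(C)C
F2 | step 7 | racemic 5-bromo-2-isopropoxy-1-[1-(4-isopropoxy-3,5-dimethoxyphenyl)propan-2-yl]-3-methoxybenzene | COc1cc(Br)cc(C(C)Cc2cc(OC)c(OC(C)C)c(OC)c2)c1OC(C)C
F3 | step 6 | 5-bromo-1-ethynyl-2-isopropoxy-3-methoxybenzene | C#Cc1cc(Br)cc(OC)c1OC(C)C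
F4 | step 6 | 5-bromo-1-[(E)-1-iodoprop-1-en-2-yl]-2-isopropoxy-3-methoxybenzene | I/C=C(C)/c1cc(Br)cc(OC)c1OC(C)C
F5 | step 6 | 5-bromo-2-isopropoxy-1,3-dimethoxybenzene | COc1cc(Br)cc(OC)c1OC(C)C
F6 | step 6 | (4-isopropoxy-3,5-dimethoxyphenyl)boronic acid | COc1cc(B(O)O)cc(OC)c1OC(C)C
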